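**Retrosynthetic overview**

- The strategy rests on ring A, the benzoate ring (C1 CO2Me, C2 H, C3 OH, C4 H, C5 OMe, C6 aroyl). Its two acceptors sit on adjacent carbons C1/C6 and its oxygens are meta (3-OH, 5-OMe), the pattern left by a 1,1-dimethoxy-3-silyloxybutadiene adding to an aroyl propiolate.
- The last operation only removes the two MOM groups from the ring B phenols (ring B: C1' C=O, C2'/C6' OH, C4' Me, C5' Cl).
- The key disconnection cuts C1–C2 and C5–C6 of ring A: a [4+2] benzannulation of an acetylenic keto ester that already carries the complete, MOM-protected ring B. Ring B is bought as orcinol and ring A is the only ring formed.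
- The ynone comes from the ring B aldehyde by addition of lithiated methyl propiolate and oxidation. The aldehyde comes from orcinol by chlorination, MOM protection and lithiation/formylation between the two oxygens.
- The diene comes from 1,1-dimethoxyethene by C-acetylation and O-silylation of the derived dienolate.

Key step: step 8

Remark: the target has no stereocentre and the benzophenone is assumed to show no isolable atropisomerism, so the given SMILES is a single achiral compound. Alcohol 10 is made as the racemate because its carbinol centre is removed in step 5.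

**Route**

Step 1
Reactants: 1 orcinol (5-methylbenzene-1,3-diol)
Product: 2 4-chloro-5-methylbenzene-1,3-diol
Conditions: SO2Cl2 (1.0 equiv), Et2O, 0 °C → rt
Reagents that add atoms: sulfuryl chloride, O=S(=O)(Cl)Cl
Why: Electrophilic aromatic chlorination of the resorcinol should go mainly at C4 (para to one OH, ortho to the other) in ether, and one equivalent of reagent limits dichlorination.

Step 2
Reactants: 2 4-chloro-5-methylbenzene-1,3-diol
Product: 3 2-chloro-1,5-bis(methoxymethoxy)-3-methylbenzene
Conditions: MOMCl (2.6 equiv), iPr2NEt (3 equiv), CH2Cl2, 0 °C → rt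
Reagents that add atoms: chloromethyl methyl ether, COCCl
Why: O-alkylation of both phenols gives MOM ethers, which are stable to organolithiums, direct the later ortho-lithiation and keep the phenols away from the ynone.

Step 3
Reactants: 3 2-chloro-1,5-bis(methoxymethoxy)-3-methylbenzene
Product: 6 3-chloro-2,6-bis(methoxymethoxy)-4-methylbenzaldehyde, via aryllithium 4 (not isolated), via lithium hemiaminal alkoxide 5 (not isolated)
Conditions: n-BuLi (1.2 equiv), THF, 0 °C; DMF, 0 °C → rt; H2O
Reagents that add atoms: N,N-dimethylformamide, CN(C)C=O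
Why: Directed ortho-metalation should occur at the only CH flanked by two MOM ethers, the aryl chloride being inert to n-BuLi at 0 °C and having no ortho hydrogen for aryne formation; formylation of the aryllithium with DMF then gives the aldehyde on aqueous work-up.

Step 4
Reactants: 6 3-chloro-2,6-bis(methoxymethoxy)-4-methylbenzaldehyde; 7 methyl propiolate
Product: 10 racemic methyl 4-[3-chloro-2,6-bis(methoxymethoxy)-4-methylphenyl]-4-hydroxybut-2-ynoate, via methyl 3-lithiopropiolate 8 (not isolated), via lithium alkoxide 9 (not isolated)
Conditions: 7 (1.5 equiv), LDA (1.5 equiv), THF, −78 °C; then 6, −78 °C; AcOH quench at −78 °C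
Reagents that add atoms: none
Why: 1,2-Addition of a lithium acetylide to the aldehyde, with the lithiated propiolate kept at −78 °C where it is stable; the carbinol centre forms as a racemate and is erased in step 5.

Step 5
Reactants: 10 racemic methyl 4-[3-chloro-2,6-bis(methoxymethoxy)-4-methylphenyl]-4-hydroxybut-2-ynoate
Product: 11 methyl 4-[3-chloro-2,6-bis(methoxymethoxy)-4-methylphenyl]-4-oxobut-2-ynoate
Conditions: Dess–Martin periodinane (1.3 equiv), CH2Cl2, 0 °C → rt; dilution with Et2O/pentane and filtration through a short silica pad (no aqueous nucleophiles)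
Reagents that add atoms: none
Why: Dess–Martin oxidation of the benzylic, propargylic alcohol runs under nearly neutral conditions that the MOM ethers tolerate, and the non-aqueous work-up spares the electrophilic ynone, which should be used at once.

Step 6
Reactants: 12 1,1-dimethoxyethene
Product: 13 4,4-dimethoxybut-3-en-2-one
Conditions: 12 (2.2 equiv), AcCl (1.0 equiv), Et2O, 0 °C → rt; distillation
Reagents that add atoms: acetyl chloride, CC(Cl)=O
Why: C-Acylation of the nucleophilic ketene acetal by the acid chloride; the second equivalent of ketene acetal takes up the HCl and ends as methyl acetate and chloromethane.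

Step 7
Reactants: 13 4,4-dimethoxybut-3-en-2-one
Product: 15 1,1-dimethoxy-3-(trimethylsilyloxy)buta-1,3-diene, via lithium dienolate 14 (not isolated)
Conditions: LDA (1.05 equiv), THF, −78 °C; TMSCl (1.2 equiv), −78 → 0 °C; pentane, filtration, distillation; used directly
Reagents that add atoms: chlorotrimethylsilane, C[Si](C)(C)Cl
Why: Kinetic deprotonation of the methyl ketone (α′ position of the vinylogous carbonate) and O-silylation of the cross-conjugated dienolate is standard silyl dienol ether formation.

Step 8
Reactants: 11 methyl 4-[3-chloro-2,6-bis(methoxymethoxy)-4-methylphenyl]-4-oxobut-2-ynoate; 15 1,1-dimethoxy-3-(trimethylsilyloxy)buta-1,3-diene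
Product: 18 methyl 2-[3-chloro-2,6-bis(methoxymethoxy)-4-methylbenzoyl]-5-hydroxy-3-methoxybenzoate, via cyclohexadiene ketal cycloadduct 16 (not isolated), via aryl trimethylsilyl ether 17 (not isolated)
Conditions: 15 (2 equiv), PhMe, 0 °C → rt, then 60 °C; evaporation; K2CO3 (cat.), MeOH, rt; aq. NH4Cl
Reagents that add atoms: none
Why: The electron-rich diene 15 should add to the electron-poor alkyne of 11 in a normal-demand, strongly asynchronous Diels–Alder reaction (the stepwise limit, conjugate addition followed by closure of the allenolate onto the dimethoxycarbenium ion, gives the same adduct), forming C1–C2 and C5–C6 of ring A. The closest known reaction type is the benzannulation of 1,1-dialkoxy-3-silyloxybuta-1,3-dienes (Brassard-type dienes) with acetylenic ketones and esters. Ring A closes as a six-membered carbocycle by [4+2] cycloaddition, 1,4-elimination of methanol from ketal 16 aromatises it to 17, and methanolysis of the aryl silyl ether gives 18. No stereocentre is created. Only regioselectivity is needed: the CH2 terminus, the most nucleophilic carbon of 15, must bond to the alkyne carbon bearing CO2Me, which is secured because that carbon is β to the ketone, the stronger acceptor, so the acetal carbon bonds to the aroyl-bearing carbon and places OMe next to the ketone and OH para to it. The MOM ethers keep the ring B phenols from adding to the ynone (chromone formation), and the tetra-ortho-substituted ketone is never made by attack on a crowded carbonyl because ring A is grown around it.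

Step 9
Reactants: 18 methyl 2-[3-chloro-2,6-bis(methoxymethoxy)-4-methylbenzoyl]-5-hydroxy-3-methoxybenzoate
Product: 19 monochlorosulochrin (methyl 2-(3-chloro-2,6-dihydroxy-4-methylbenzoyl)-5-hydroxy-3-methoxybenzoate)
Conditions: HCl (1.25 M in MeOH), rt → 40 °C
Reagents that add atoms: none
Why: Acid-catalysed acetal exchange in methanol should remove both aryl MOM ethers, which are ortho to the ketone and cleave readily, while the methyl ester, methyl ether and aryl chloride are inert.

**Compound list**

1 | orcinol (5-methylbenzene-1,3-diol) | Cc1cc(O)cc(O)c1 | starting material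
2 | 4-chloro-5-methylbenzene-1,3-diol | Cc1cc(O)cc(O)c1Cl | intermediate
3 | 2-chloro-1,5-bis(methoxymethoxy)-3-methylbenzene | Cc1cc(OCOC)cc(OCOC)c1Cl | intermediate
4 | [3-chloro-2,6-bis(methoxymethoxy)-4-methylphenyl]lithium (formed in situ) | [Li]c1c(OCOC)cc(C)c(Cl)c1OCOC | intermediate
5 | lithium [3-chloro-2,6-bis(methoxymethoxy)-4-methylphenyl](dimethylamino)methanolate (formed in situ, racemic) | [Li]OC(N(C)C)c1c(OCOC)cc(C)c(Cl)c1OCOC | intermediate
6 | 3-chloro-2,6-bis(methoxymethoxy)-4-methylbenzaldehyde | O=Cc1c(OCOC)cc(C)c(Cl)c1OCOC | intermediate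
7 | methyl propiolate | C#CC(=O)OC | starting material
8 | methyl 3-lithiopropiolate (formed in situ) | [Li]C#CC(=O)OC | intermediate
9 | lithium alkoxide of 10 (formed in situ, racemic) | COC(=O)C#CC(O[Li])c1c(OCOC)cc(C)c(Cl)c1OCOC | intermediate
10 | racemic methyl 4-[3-chloro-2,6-bis(methoxymethoxy)-4-methylphenyl]-4-hydroxybut-2-ynoate | COC(=O)C#CC(O)c1c(OCOC)cc(C)c(Cl)c1OCOC | intermediate
11 | methyl 4-[3-chloro-2,6-bis(methoxymethoxy)-4-methylphenyl]-4-oxobut-2-ynoate | COC(=O)C#CC(=O)c1c(OCOC)cc(C)c(Cl)c1OCOC | intermediate
12 | 1,1-dimethoxyethene | C=C(OC)OC | starting material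
13 | 4,4-dimethoxybut-3-en-2-one | CC(=O)C=C(OC)OC | intermediate
14 | lithium 4,4-dimethoxybuta-1,3-dien-2-olate (formed in situ) | [Li]OC(=C)C=C(OC)OC | intermediate
15 | 1,1-dimethoxy-3-(trimethylsilyloxy)buta-1,3-diene | COC(OC)=CC(=C)O[Si](C)(C)C | intermediate
16 | methyl 2-[3-chloro-2,6-bis(methoxymethoxy)-4-methylbenzoyl]-3,3-dimethoxy-5-(trimethylsilyloxy)cyclohexa-1,4-diene-1-carboxylate (formed in situ) | COC(=O)C1=C(C(=O)c2c(OCOC)cc(C)c(Cl)c2OCOC)C(OC)(OC)C=C(O[Si](C)(C)C)C1 | intermediate
17 | methyl 2-[3-chloro-2,6-bis(methoxymethoxy)-4-methylbenzoyl]-3-methoxy-5-(trimethylsilyloxy)benzoate (formed in situ) | COC(=O)c1cc(O[Si](C)(C)C)cc(OC)c1C(=O)c1c(OCOC)cc(C)c(Cl)c1OCOC | intermediate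
18 | methyl 2-[3-chloro-2,6-bis(methoxymethoxy)-4-methylbenzoyl]-5-hydroxy-3-methoxybenzoate | COC(=O)c1cc(O)cc(OC)c1C(=O)c1c(OCOC)cc(C)c(Cl)c1OCOC | intermediate
19 | monochlorosulochrin | COC(=O)c1cc(O)cc(OC)c1C(=O)c1c(O)cc(C)c(Cl)c1O | target

**Step count**

Total step count: 9. Longest linear sequence: 7 (steps 1–5, 8, 9); steps 6–7 form the two-step diene branch.

**Steps most likely to fail**

1. Step 8. The trimethylsilyl enol ether may be lost hydrolytically, either from the diene before it meets the ynone or from the primary adduct, so that the sequence stalls at non-aromatised addition products while the fragile ynone decomposes. The fallback sets out from 13 and 11 and changes the diene partner and the staging. Silylation of 13 with TBSOTf/Et3N (Et2O, 0 °C) should give the more robust 3-(tert-butyldimethylsilyloxy)-1,1-dimethoxybuta-1,3-diene F1, which tolerates purification and heating. Cycloaddition with 11 (PhMe, rt → 80 °C) should lead through the cyclohexadiene ketal F2 to the isolable methyl 5-(tert-butyldimethylsilyloxy)-2-[3-chloro-2,6-bis(methoxymethoxy)-4-methylbenzoyl]-3-methoxybenzoate F3. After chromatography, F3 is desilylated in a separate step with TBAF/AcOH (THF, 0 °C), coming back to the route at 18.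

2. Step 4. Self-condensation of the lithiated propiolate may outrun its addition to the hindered, electron-rich aldehyde. The fallback sets out from 6 and builds the chain as C2 then C1. Ethynylmagnesium bromide (THF, 0 °C) should add to give 1-[3-chloro-2,6-bis(methoxymethoxy)-4-methylphenyl]prop-2-yn-1-ol F4. Double deprotonation with n-BuLi (2.1 equiv, THF, −78 °C) gives the dilithio alkoxide acetylide F5. Carboxylation with CO2 and brief cold acidification to pH 3–4 gives 4-[3-chloro-2,6-bis(methoxymethoxy)-4-methylphenyl]-4-hydroxybut-2-ynoic acid F6. Esterification with TMSCHN2 (PhMe/MeOH, 0 °C) comes back to the route at 10.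

3. Step 1. Chlorination between the two hydroxyl groups and double chlorination may compete with the wanted monochlorination at C4. The fallback sets out from 1 and moves the chlorination to a stage where symmetry removes the regiochemical question. MOM protection (MOMCl, iPr2NEt, CH2Cl2) gives 1,3-bis(methoxymethoxy)-5-methylbenzene F7. Lithiation between the oxygens (n-BuLi, THF, 0 °C) gives [2,6-bis(methoxymethoxy)-4-methylphenyl]lithium F8, and DMF converts it through the lithium hemiaminal alkoxide F9 into 2,6-bis(methoxymethoxy)-4-methylbenzaldehyde F10 after aqueous work-up. The two free ring positions of F10 are equivalent, each ortho and para to an acetal oxygen and meta to the formyl group. Chlorination with NCS (1.0 equiv, DMF, rt → 50 °C) comes back to the route at 6.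

**Further compounds**

F1 | step 8 | 3-(tert-butyldimethylsilyloxy)-1,1-dimethoxybuta-1,3-diene | COC(OC)=CC(=C)O[Si](C)(C)C(C)(C)C
F2 | step 8 | methyl 5-(tert-butyldimethylsilyloxy)-2-[3-chloro-2,6-bis(methoxymethoxy)-4-methylbenzoyl]-3,3-dimethoxycyclohexa-1,4-diene-1-carboxylate | COC(=O)C1=C(C(=O)c2c(OCOC)cc(C)c(Cl)c2OCOC)C(OC)(OC)C=C(O[Si](C)(C)C(C)(C)C)C1
F3 | step 8 | methyl 5-(tert-butyldimethylsilyloxy)-2-[3-chloro-2,6-bis(methoxymethoxy)-4-methylbenzoyl]-3-methoxybenzoate | COC(=O)c1cc(O[Si](C)(C)C(C)(C)C)cc(OC)c1C(=O)c1c(OCOC)cc(C)c(Cl)c1OCOC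
F4 | step 4 | 1-[3-chloro-2,6-bis(methoxymethoxy)-4-methylphenyl]prop-2-yn-1-ol (racemic) | C#CC(O)c1c(OCOC)cc(C)c(Cl)c1OCOC
F5 | step 4 | dilithio alkoxide acetylide of F4 (formed in situ) | [Li]C#CC(O[Li])c1c(OCOC)cc(C)c(Cl)c1OCOC
F6 | step 4 | 4-[3-chloro-2,6-bis(methoxymethoxy)-4-methylphenyl]-4-hydroxybut-2-ynoic acid (racemic) | OC(=O)C#CC(O)c1c(OCOC)cc(C)c(Cl)c1OCOC
F7 | step 1 | 1,3-bis(methoxymethoxy)-5-methylbenzene | Cc1cc(OCOC)cc(OCOC)c1
F8 | step 1 | [2,6-bis(methoxymethoxy)-4-methylphenyl]lithium (formed in situ) | [Li]c1c(OCOC)cc(C)cc1OCOC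
F9 | step 1 | lithium [2,6-bis(methoxymethoxy)-4-methylphenyl](dimethylamino)methanolate (formed in situ, racemic) | [Li]OC(N(C)C)c1c(OCOC)cc(C)cc1OCOC
F10 | step 1 | 2,6-bis(methoxymethoxy)-4-methylbenzaldehyde | O=Cc1c(OCOC)cc(C)cc1OCOC
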